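**Retrosynthetic overview**
- The lactone ring is formed last. Cut C4–O back to a Δ4-1,2-dioxine-3-acetic acid. The carboxyl group adds 5-exo to C4=C5, with Br+ standing in for H+, and Br is then replaced by H.
- This lactonisation is run as a catalytic kinetic resolution, which fixes the absolute configuration.
- The peroxide ring is formed first. Cut C3–O and C6–O together, back to the achiral (3E,5E)-dienoic acid plus O2. This is a suprafacial singlet-oxygen [4+2], so the two alkene geometries become the C3/C6 relative configuration.
- The dienoic acid comes from the dienol by oxidation. Its C4–C5 bond comes from an alkenyl–alkenyl Negishi coupling of two stereodefined halves, made by methylalumination of octadec-1-yne and hydrozirconation of pent-3-yn-1-ol.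

Numbering used in names: polyketide numbering. C1 is the carboxyl/lactone carbon, C3 and C6 carry the O–O bridge, and C4 carries the lactone oxygen.

Assumption: the sense of enantiomer selection in step 5 cannot be predicted with certainty. The catalyst is defined as the pseudo-enantiomer, (DHQ)2PHAL or (DHQD)2PHAL, that in a test run lactonises the (3S,6R) acid faster.

**Step 1**
Reactants: 1 octadec-1-yne
Product: 3 (E)-1-iodo-2-methyloctadec-1-ene, via alkenyldimethylalane 2 (not isolated)
Conditions: AlMe3 (2 equiv), Cp2ZrCl2 (0.2 equiv), CH2Cl2, 0 °C to rt; then I2, THF, −30 to 0 °C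
Reagents that add atoms: trimethylaluminium C[Al](C)C; iodine [I][I]
Why: Zirconium-catalysed methylalumination of a terminal alkyne (Negishi carboalumination) is a syn addition that puts CH3 on the internal carbon and Al on the terminus, and iodinolysis of the C–Al bond goes with retention, so the later C5=C6 geometry (chain trans to C4) is fixed here.

**Step 2**
Reactants: 3 (E)-1-iodo-2-methyloctadec-1-ene; 4 pent-3-yn-1-ol
Product: 6 (3E,5E)-4,6-dimethyldocosa-3,5-dien-1-ol, via bis-zirconated pentenolate 5 (not isolated)
Conditions: 4, Cp2Zr(H)Cl (2.3 equiv), THF, rt to 40 °C; then 3, Pd(PPh3)4 (5 mol%), ZnCl2 (20 mol%), THF, rt; aq. NH4Cl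
Reagents that add atoms: none
Why: Syn-hydrozirconation, with excess Cp2Zr(H)Cl equilibrating Zr to the less hindered, methyl-bearing alkyne carbon after the OH is masked as its zirconium alkoxide, followed by Negishi alkenyl–alkenyl coupling (zerovalent palladium, ZnCl2 as transmetalation shuttle) with retention at both sp2 carbons, gives the (3E,5E)-diene.

**Step 3**
Reactants: 6 (3E,5E)-4,6-dimethyldocosa-3,5-dien-1-ol
Product: 8 (3E,5E)-4,6-dimethyldocosa-3,5-dienoic acid, via dienal 7 (not isolated)
Conditions: TEMPO (20 mol%), PhI(OAc)2 (2.2 equiv), MeCN/CH2Cl2/H2O, rt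
Reagents that add atoms: water O
Why: Oxoammonium (TEMPO/PhI(OAc)2) oxidation takes the primary alcohol through the aldehyde hydrate to the acid under nearly neutral conditions, which avoids migration of the 3,5-diene into conjugation with the carboxyl group and leaves both alkene geometries untouched.

**Step 4**
Reactants: 8 (3E,5E)-4,6-dimethyldocosa-3,5-dienoic acid
Product: 9 rac-2-[(3S,6R)-6-hexadecyl-4,6-dimethyl-3,6-dihydro-1,2-dioxin-3-yl]acetic acid (CH2CO2H and hexadecyl cis)
Conditions: O2, tetraphenylporphyrin (0.5 mol%), visible light, CH2Cl2, −20 °C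
Reagents that add atoms: dioxygen O=O
Why: In this singlet-oxygen [4+2] cycloaddition (photooxygenation, the presumed biogenetic peroxide formation) the 4-methyl group biases the diene towards s-cis, and suprafacial addition to the (3E,5E)-diene makes the two outside groups (CH2CO2H on C3, hexadecyl on C6) cis, so the C3/C6 relative configuration follows directly from the alkene geometries and the product is a racemate.

**Step 5**
Reactants: 9 rac-2-[(3S,6R)-6-hexadecyl-4,6-dimethyl-3,6-dihydro-1,2-dioxin-3-yl]acetic acid
Product: 10 (3S,4R,5S,6R)-5-bromo-3,6-epidioxy-4,6-dimethyldocosan-4-olide (cis-fused bromolactone, Br anti to the lactone oxygen)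
Conditions: (DHQ)2PHAL or (DHQD)2PHAL (10 mol%, the pseudo-enantiomer that furnishes 10), NBS (0.48 equiv), CHCl3/hexane 1:1, −40 °C; aq. NaHCO3 wash removes unreacted acid; recrystallise
Reagents that add atoms: N-bromosuccinimide O=C1CCC(=O)N1Br
Why: Proposed new method: this is an enantiomer-selective catalytic bromolactonisation of a racemic dioxine acid, in which the carboxylate is ion-paired to the protonated quinuclidine inside the chiral pocket (which also keeps the amine from triggering base-induced peroxide cleavage), catalyst-bound NBS delivers Br+ to the C4=C5 face anti to the side chain, the carboxyl oxygen closes 5-exo on the tertiary C4 from the face that carries C2 (only the cis-fused lactone is possible, so C4 follows from C3 and Br ends anti on C5), and the faster cyclisation of the better-fitting (3S,6R) acid fixes the absolute configuration at about 45% conversion; the closest known reactions are bis-cinchona-catalysed asymmetric halolactonisation of pent-4-enoic acids, kinetic resolution of racemic olefinic acids and amides by catalytic halocyclisation, and racemic halolactonisation of this same dioxine ring system.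

**Step 6**
Reactants: 10 (3S,4R,5S,6R)-5-bromo-3,6-epidioxy-4,6-dimethyldocosan-4-olide
Product: 11 (3S,4S,6R)-3,6-epidioxy-4,6-dimethyldocosan-4-olide = (3R,4aS,7aS)-3-hexadecyl-3,4a-dimethyltetrahydrofuro[3,2-c][1,2]dioxin-6-one (target)
Conditions: Bu3SnH (1.3 equiv), Et3B (0.2 equiv), trace air, toluene, 0 °C
Reagents that add atoms: none
Why: In this radical chain hydrodebromination Bu3Sn• abstracts the secondary bromine far faster than it attacks a dialkyl peroxide, the ring geometry of the C5 radical disfavours backside attack on the O–O bond, and fast hydrogen transfer gives the C5 methylene without touching C3, C4 or C6.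

**Compound list**
1 | octadec-1-yne | CCCCCCCCCCCCCCCCC#C | starting material
2 | (E)-dimethyl(2-methyloctadec-1-enyl)alane | CCCCCCCCCCCCCCCC/C(C)=C/[Al](C)C | intermediate (not isolated)
3 | (E)-1-iodo-2-methyloctadec-1-ene | CCCCCCCCCCCCCCCC/C(C)=C/I | intermediate
4 | pent-3-yn-1-ol | CC#CCCO | starting material
5 | (E)-4-[chlorobis(cyclopentadienyl)zirconio]pent-3-enyl chlorozirconocene alkoxide | Cl[Zr](C1C=CC=C1)(C1C=CC=C1)/C(C)=C/CCO[Zr](Cl)(C1C=CC=C1)C1C=CC=C1 | intermediate (not isolated)
6 | (3E,5E)-4,6-dimethyldocosa-3,5-dien-1-ol | CCCCCCCCCCCCCCCC/C(C)=C/C(C)=C/CCO | intermediate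
7 | (3E,5E)-4,6-dimethyldocosa-3,5-dienal | CCCCCCCCCCCCCCCC/C(C)=C/C(C)=C/CC=O | intermediate (not isolated)
8 | (3E,5E)-4,6-dimethyldocosa-3,5-dienoic acid | CCCCCCCCCCCCCCCC/C(C)=C/C(C)=C/CC(=O)O | intermediate
9 | rac-2-[(3S,6R)-6-hexadecyl-4,6-dimethyl-3,6-dihydro-1,2-dioxin-3-yl]acetic acid (racemate; the enantiomer carried on is drawn) | CCCCCCCCCCCCCCCC[C@]1(C)C=C(C)[C@H](CC(=O)O)OO1 | intermediate
10 | (3S,4R,5S,6R)-5-bromo-3,6-epidioxy-4,6-dimethyldocosan-4-olide | CCCCCCCCCCCCCCCC[C@]1(C)[C@@H](Br)[C@]2(C)OC(=O)C[C@@H]2OO1 | intermediate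
11 | (3S,4S,6R)-3,6-epidioxy-4,6-dimethyldocosan-4-olide | CCCCCCCCCCCCCCCC[C@]1(C)C[C@]2(C)OC(=O)C[C@@H]2OO1 | target

**Total step count:** 6. **Longest linear sequence:** 6 (1 → 3 → 6 → 8 → 9 → 10 → 11); 4 enters directly in step 2.

**Three steps most likely to fail**

1. Step 5. The selectivity factor may be too low for this all-alkyl alkene. The fallback is a covalent resolution with a chiral amine that the lactonisation itself expels.
   - It sets out from 9. EDC/HOBt coupling with (S)-1-phenylethylamine at 0 °C gives the (3S,6R,S) amide F1 and the (3R,6S,S) amide F2, which are separated on silica gel.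
   - F1 is treated with NBS in THF/water. The amide carbonyl oxygen closes on C4 and the aqueous medium releases the amine.
   - The fallback comes back to the route at 10.

2. Step 4. An ene reaction, or partial loss of C6 fidelity through a stepwise addition, may compete with a clean [4+2]. The fallback switches to the other biogenetic proposal, conjugate addition of a C6 hydroperoxide to a butenolide.
   - It sets out from 8. Cinchona-catalysed 5-endo bromolactonisation (NBS, (DHQD)2PHAL) gives the (4R,5S)-4-bromo-5-alkenyl lactone F3, and DBU removes HBr to give the (R)-butenolide F4.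
   - Co(thd)2 (bis(2,2,6,6-tetramethylheptane-3,5-dionato)cobalt), O2 and Et3SiH place a silylperoxy group on C6 to give the silyl peroxide F5 as both C6 epimers. HF·pyridine then frees the hydroperoxide F6.
   - Et2NH in CF3CH2OH closes the dioxane by oxa-Michael addition, cis to the tether.
   - The fallback comes back to the route at 11 after chromatographic removal of the 6-epimer F7.

3. Step 6. Tin or C5 radicals may attack the O–O bond. The fallback makes no carbon–halogen bond in the compound that is carried on.
   - It sets out from 9. The resolution is run in the opposite sense ((DHQ)2PHAL or (DHQD)2PHAL, the one that leaves F8 unreacted; NBS, about 60% conversion). The (3S,6R) acid F8 is recovered by base extraction in high ee, while its antipode ends up as the enantiomeric bromolactone F9.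
   - Divalent mercury acetate Hg(OAc)2 in THF closes the lactone of F8 to the 5-acetoxymercurio lactone F10.
   - Alkaline NaBH4 in the same flask replaces Hg by H. This is oxymercuration–demercuration, a peroxide-tolerant formal hydrolactonisation with very fast in-cage hydrogen transfer.
   - The fallback comes back to the route at 11.

**Further compounds**
F1 | step 5 | (S)-1-phenylethylamide of the (3S,6R) acid | CCCCCCCCCCCCCCCC[C@]1(C)C=C(C)[C@H](CC(=O)N[C@@H](C)c2ccccc2)OO1
F2 | step 5 | (S)-1-phenylethylamide of the (3R,6S) acid | CCCCCCCCCCCCCCCC[C@@]1(C)C=C(C)[C@@H](CC(=O)N[C@@H](C)c2ccccc2)OO1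
F3 | step 4 | (4R,5S)-4-bromo-5-methyl-5-[(E)-2-methyloctadec-1-enyl]dihydrofuran-2(3H)-one | CCCCCCCCCCCCCCCC/C(C)=C/[C@]1(C)OC(=O)C[C@H]1Br
F4 | step 4 | (R)-5-methyl-5-[(E)-2-methyloctadec-1-enyl]furan-2(5H)-one | CCCCCCCCCCCCCCCC/C(C)=C/[C@]1(C)OC(=O)C=C1
F5 | step 4 | (5S)-5-methyl-5-[2-methyl-2-(triethylsilylperoxy)octadecyl]furan-2(5H)-one, both C6 epimers | CCCCCCCCCCCCCCCCC(C)(OO[Si](CC)(CC)CC)C[C@]1(C)OC(=O)C=C1
F6 | step 4 | (5S)-5-(2-hydroperoxy-2-methyloctadecyl)-5-methylfuran-2(5H)-one, both C6 epimers | CCCCCCCCCCCCCCCCC(C)(OO)C[C@]1(C)OC(=O)C=C1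
F7 | step 4 | (3S,4S,6S)-3,6-epidioxy-4,6-dimethyldocosan-4-olide (6-epimer of 11) | CCCCCCCCCCCCCCCC[C@@]1(C)C[C@]2(C)OC(=O)C[C@@H]2OO1
F8 | step 6 | 2-[(3S,6R)-6-hexadecyl-4,6-dimethyl-3,6-dihydro-1,2-dioxin-3-yl]acetic acid, single enantiomer | CCCCCCCCCCCCCCCC[C@]1(C)C=C(C)[C@H](CC(=O)O)OO1
F9 | step 6 | (3R,4S,5R,6S)-5-bromo-3,6-epidioxy-4,6-dimethyldocosan-4-olide (enantiomer of 10) | CCCCCCCCCCCCCCCC[C@@]1(C)[C@H](Br)[C@@]2(C)OC(=O)C[C@H]2OO1
F10 | step 6 | 5-acetoxymercurio analogue of 10 (Hg anti to the lactone oxygen) | CCCCCCCCCCCCCCCC[C@]1(C)[C@@H]([Hg]OC(C)=O)[C@]2(C)OC(=O)C[C@@H]2OO1
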